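**Target:** methyl (5E,7E,12R,14Z)-10-bromo-12-hydroxy-9-oxoprosta-5,7,10,14-tetraen-1-oate (the bromovulone of the given SMILES).

**Strategy.** In prostanoid numbering, C7–C8–C9–C10 of the target is an acetoacetate unit (C7 ester carbon, C9 ketone) and C11–C12, with the tertiary C12–O bond, is a 2-silyloxyalkene; ring C8–C12 is therefore cut at C10–C11 and C8–C12. A chiral dirhodium catalyst turns a silyl-protected enoldiazoacetate into an enol-carbene that is annulated (3+2) with a silyl enol ether, forming both bonds, the five-membered ring and the C12 stereocentre in one operation. The precursors are the triisopropylsilyl enol ether of methyl diazoacetoacetate and the bis(triethylsilyl) enol ether of 4-hydroxybutan-2-one. Side chains (Z-Wittig, alkenylzinc), dienone unmasking and enolate-based C10 bromination/dehydrogenation follow.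

Key step: step 5

Assumption: the sense of asymmetric induction of the (S)-prolinate ligands with this pair of reactants cannot be assigned in advance; the route is written for Rh2(S-DOSP)4, and Rh2(R-DOSP)4 would be used if the opposite enantiomer of 8 were to predominate.

Remark: atoms are labelled by prostanoid numbering of the target; the C12 descriptor is S in 8–20 and R from 21 onwards only because C11 then outranks C13, no bond to C12 being made or broken after step 5.

**Route**

Step 1
Reactants: 1 methyl acetoacetate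
Product: 2 methyl 2-diazo-3-oxobutanoate
Conditions: 4-acetamidobenzenesulfonyl azide, Et3N, MeCN, 0 °C → rt
Reagents that add atoms: 4-acetamidobenzenesulfonyl azide, CC(=O)Nc1ccc(cc1)S(=O)(=O)N=[N+]=[N-]
Why: Regitz diazo transfer, in which the amine-generated enolate of the 1,3-dicarbonyl compound attacks the terminal azide nitrogen and the adduct fragments to the diazo ester and the sulfonamide.

Step 2
Reactants: 2 methyl 2-diazo-3-oxobutanoate
Product: 3 methyl 2-diazo-3-(triisopropylsilyloxy)but-3-enoate
Conditions: i-Pr3SiOTf, Et3N, CH2Cl2, 0 °C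
Reagents that add atoms: triisopropylsilyl trifluoromethanesulfonate, CC(C)[Si](OS(=O)(=O)C(F)(F)F)(C(C)C)C(C)C
Why: Soft enolisation and O-silylation of the acetyl group (silyl triflate with a tertiary amine) gives the enoldiazoacetate, the triisopropylsilyl group being chosen because it stabilises the diazo compound and later the ring enol ether towards base, hydride and chromatography.

Step 3
Reactants: 4 4-hydroxybutan-2-one
Product: 5 4-(triethylsilyloxy)butan-2-one
Conditions: Et3SiCl, imidazole, CH2Cl2, 0 °C
Reagents that add atoms: chlorotriethylsilane, CC[Si](Cl)(CC)CC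
Why: Imidazole-promoted O-silylation of the primary alcohol, a triethylsilyl ether being chosen because as a primary ether it can later be oxidised directly to the aldehyde in the presence of the two hindered silyl groups.

Step 4
Reactants: 5 4-(triethylsilyloxy)butan-2-one
Product: 7 triethyl{[4-(triethylsilyloxy)but-1-en-2-yl]oxy}silane, via lithium enolate 6 (not isolated)
Conditions: LiN(i-Pr)2, THF, −78 °C; Et3SiCl, −78 → 0 °C
Reagents that add atoms: chlorotriethylsilane, CC[Si](Cl)(CC)CC
Why: Kinetic enolate formation with the hindered amide base removes a methyl (C11) proton and O-silylation traps the terminal enolate as the 1,1-disubstituted enol ether, any enolate formed towards C13 being lost by β-elimination and not carried into the product.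

Step 5
Reactants: 3 methyl 2-diazo-3-(triisopropylsilyloxy)but-3-enoate; 7 triethyl{[4-(triethylsilyloxy)but-1-en-2-yl]oxy}silane
Product: 8 methyl (5S)-5-(triethylsilyloxy)-5-[2-(triethylsilyloxy)ethyl]-2-(triisopropylsilyloxy)cyclopent-1-ene-1-carboxylate
Conditions: Rh2(S-DOSP)4, dirhodium tetrakis[(S)-N-(4-dodecylphenylsulfonyl)prolinate] (1 mol %), 7 (1.5 equiv), CH2Cl2–pentane, −78 → −40 °C, slow addition of 3
Reagents that add atoms: none
Why: Proposed new method: loss of N2 from 3 at the divalent rhodium centre gives a rhodium enol-carbene whose vinylogous CH2 (C10) is electrophilic, the nucleophilic CH2 (C11) of 7 adds there to give a zwitterion with a vinyl–rhodium bond at C8 and a triethylsilyloxocarbenium ion at C12, and C8 then attacks C12 with release of the catalyst. The closest known reaction type is the dirhodium-catalysed formal (3+2) annulation of vinyldiazoacetates and enoldiazoacetates with vinyl ethers and indoles. Ring C8–C12 closes by a 5-exo-trig attack on the C12=O+ bond from the ring-embedded C8 (formally 5-(enolendo)-exo-trig), which is feasible because the in-plane C8–Rh σ bond and not the enol π system is the nucleophile. C12, the only new stereocentre, is set in the C8–C12 bond formation by the chiral prolinate ligand sphere, which must distinguish the two faces of the oxocarbenium ion while it is still ion-paired to rhodium at low temperature in a weakly polar medium. The step needs attack at C10 instead of at the carbene carbon (no cyclopropanation or insertion) and ring closure faster than silyl transfer, which the unsubstituted vinyl terminus of 3, the high π-nucleophilicity of the 1,1-disubstituted enol ether 7 and the bulk of both silyl groups should secure.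

Step 6
Reactants: 8 methyl (5S)-5-(triethylsilyloxy)-5-[2-(triethylsilyloxy)ethyl]-2-(triisopropylsilyloxy)cyclopent-1-ene-1-carboxylate
Product: 10 methyl (5S)-5-(2-oxoethyl)-5-(triethylsilyloxy)-2-(triisopropylsilyloxy)cyclopent-1-ene-1-carboxylate, via alkoxysulfonium chloride 9 (not isolated)
Conditions: (COCl)2, DMSO, CH2Cl2, −78 → −40 °C; Et3N, −78 → 0 °C
Reagents that add atoms: none
Why: Swern oxidation with oxidative desilylation, in which the chlorosulfonium reagent cleaves only the unhindered primary Si–O bond to give the alkoxysulfonium salt that triethylamine collapses to the C14 aldehyde, whereas the tertiary triethylsilyl ether and the hindered, ester-conjugated triisopropylsilyl enol ether are not attacked.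

Step 7
Reactants: 10 methyl (5S)-5-(2-oxoethyl)-5-(triethylsilyloxy)-2-(triisopropylsilyloxy)cyclopent-1-ene-1-carboxylate; 11 hexyltriphenylphosphonium bromide
Product: 13 methyl (5S)-5-[(2Z)-oct-2-en-1-yl]-5-(triethylsilyloxy)-2-(triisopropylsilyloxy)cyclopent-1-ene-1-carboxylate, via hexylidenetriphenylphosphorane 12 (not isolated)
Conditions: 11, NaN(SiMe3)2, THF, 0 °C; then 10, −78 → 0 °C
Reagents that add atoms: none
Why: Wittig olefination with a non-stabilised ylide under lithium-free conditions proceeds through the kinetically favoured cis-oxaphosphetane and should give the 14Z alkene, the donor-deactivated ring ester being inert to the ylide at low temperature.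

Step 8
Reactants: 13 methyl (5S)-5-[(2Z)-oct-2-en-1-yl]-5-(triethylsilyloxy)-2-(triisopropylsilyloxy)cyclopent-1-ene-1-carboxylate
Product: 14 {(5S)-5-[(2Z)-oct-2-en-1-yl]-5-(triethylsilyloxy)-2-(triisopropylsilyloxy)cyclopent-1-en-1-yl}methanol
Conditions: i-Bu2AlH, CH2Cl2, −78 → −40 °C; aq. potassium sodium tartrate work-up
Reagents that add atoms: none
Why: Hydride reduction of the ester by i-Bu2AlH (two hydride transfers) gives the C7 allylic alcohol, there being no other reducible group and the β-silyloxy substituent preventing conjugate reduction.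

Step 9
Reactants: 14 {(5S)-5-[(2Z)-oct-2-en-1-yl]-5-(triethylsilyloxy)-2-(triisopropylsilyloxy)cyclopent-1-en-1-yl}methanol
Product: 15 (5S)-5-[(2Z)-oct-2-en-1-yl]-5-(triethylsilyloxy)-2-(triisopropylsilyloxy)cyclopent-1-ene-1-carbaldehyde
Conditions: MnO2, CH2Cl2, rt
Reagents that add atoms: none
Why: Selective allylic alcohol oxidation on MnO2 gives the β-silyloxy enal under neutral conditions that neither hydrolyse the acid-labile hydroxymethyl enol ether nor touch the isolated Z alkene.

Step 10
Reactants: 15 (5S)-5-[(2Z)-oct-2-en-1-yl]-5-(triethylsilyloxy)-2-(triisopropylsilyloxy)cyclopent-1-ene-1-carbaldehyde; 16 methyl hex-5-ynoate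
Product: 19 methyl (5E)-7-hydroxy-7-{(5S)-5-[(2Z)-oct-2-en-1-yl]-5-(triethylsilyloxy)-2-(triisopropylsilyloxy)cyclopent-1-en-1-yl}hept-5-enoate (both C7 epimers), via alkenylzirconocene chloride 17 (not isolated), via alkenyl(methyl)zinc 18 (not isolated)
Conditions: 16, Cp2Zr(H)Cl, CH2Cl2, rt; Me2Zn, −65 °C; 15, 0 °C
Reagents that add atoms: none
Why: Hydrozirconation of the terminal alkyne (syn addition, metal at the terminus) and Zr-to-Zn transmetalation give an (E)-alkenylzinc that adds 1,2 to the aldehyde but not to the methyl ester, forming C6–C7, the new C7 carbinol centre arising as a mixture of epimers that is of no consequence because step 11 removes it.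

Step 11
Reactants: 19 methyl (5E)-7-hydroxy-7-{(5S)-5-[(2Z)-oct-2-en-1-yl]-5-(triethylsilyloxy)-2-(triisopropylsilyloxy)cyclopent-1-en-1-yl}hept-5-enoate
Product: 20 methyl (5E,7E,12S,14Z)-9-oxo-12-(triethylsilyloxy)prosta-5,7,14-trien-1-oate
Conditions: PPTS (cat.), wet CH2Cl2, 0 °C
Reagents that add atoms: none
Why: Stork–Danheiser-type dehydrative unmasking, in which mild acid ionises the doubly allylic C7–OH with assistance from the enol ether and loss of the silyl group from the silyloxy-pentadienyl cation gives the C7=C8 enone with the tertiary silyl ether intact, the 7E geometry being expected because the dienyl chain turns away from the coplanar C9–OSi(i-Pr)3 group in the cation and from the carbonyl oxygen in the product.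

Step 12
Reactants: 20 methyl (5E,7E,12S,14Z)-9-oxo-12-(triethylsilyloxy)prosta-5,7,14-trien-1-oate
Product: 23 methyl (5E,7E,12R,14Z)-10-bromo-9-oxo-12-(triethylsilyloxy)prosta-5,7,14-trien-1-oate (both C10 epimers), via lithium dienolate 21 (not isolated), via trimethylsilyl dienol ether 22 (not isolated)
Conditions: LiN(SiMe3)2, Me3SiCl, THF, −78 °C; then NBS, THF, −78 °C (crude enol ether)
Reagents that add atoms: N-bromosuccinimide, O=C1CCC(=O)N1Br
Why: α-Bromination of a ketone through its silyl enol ether, in which kinetic deprotonation can only occur at C10 (C8 is sp2 and the ester is less acidic) and NBS attacks the electron-rich enol ether far faster than the isolated 14Z alkene or the electron-poor diene, the C10 centre arising as a mixture of epimers that step 13 removes.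

Step 13
Reactants: 23 methyl (5E,7E,12R,14Z)-10-bromo-9-oxo-12-(triethylsilyloxy)prosta-5,7,14-trien-1-oate
Product: 27 methyl (5E,7E,12R,14Z)-10-bromo-9-oxo-12-(triethylsilyloxy)prosta-5,7,10,14-tetraen-1-oate, via lithium bromo enolate 24 (not isolated), via bromo selenide 25 (not isolated), via selenoxide 26 (not isolated)
Conditions: LiN(SiMe3)2, THF, −78 °C; PhSeCl; then H2O2, pyridine, CH2Cl2, 0 °C → rt
Reagents that add atoms: none
Why: α-Selenenylation of the enolate of the α-bromo ketone followed by selenoxide syn-elimination, which can only take a C11 hydrogen, should introduce the C10=C11 bond with bromine retained at C10 under neutral conditions at or below room temperature.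

Step 14
Reactants: 27 methyl (5E,7E,12R,14Z)-10-bromo-9-oxo-12-(triethylsilyloxy)prosta-5,7,10,14-tetraen-1-oate
Product: 28 methyl (5E,7E,12R,14Z)-10-bromo-12-hydroxy-9-oxoprosta-5,7,10,14-tetraen-1-oate (target)
Conditions: HF·pyridine, pyridine, THF, 0 °C
Reagents that add atoms: none
Why: Fluoride-mediated cleavage of the tertiary triethylsilyl ether (Si–F bond formation) under buffered, weakly acidic conditions should free the C12 hydroxyl without exposing the base-sensitive bromo trienone to nucleophiles or base.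

**Compound list**

1 | methyl acetoacetate (methyl 3-oxobutanoate) | COC(=O)CC(C)=O | starting material
2 | methyl 2-diazo-3-oxobutanoate | COC(=O)C(=[N+]=[N-])C(C)=O | intermediate
3 | methyl 2-diazo-3-(triisopropylsilyloxy)but-3-enoate | COC(=O)C(=[N+]=[N-])C(=C)O[Si](C(C)C)(C(C)C)C(C)C | intermediate
4 | 4-hydroxybutan-2-one | CC(=O)CCO | starting material
5 | 4-(triethylsilyloxy)butan-2-one | CC(=O)CCO[Si](CC)(CC)CC | intermediate
6 | lithium 4-(triethylsilyloxy)but-1-en-2-olate | [Li]OC(=C)CCO[Si](CC)(CC)CC | intermediate (not isolated)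
7 | triethyl{[4-(triethylsilyloxy)but-1-en-2-yl]oxy}silane | C=C(CCO[Si](CC)(CC)CC)O[Si](CC)(CC)CC | intermediate
8 | methyl (5S)-5-(triethylsilyloxy)-5-[2-(triethylsilyloxy)ethyl]-2-(triisopropylsilyloxy)cyclopent-1-ene-1-carboxylate | COC(=O)C1=C(O[Si](C(C)C)(C(C)C)C(C)C)CC[C@]1(O[Si](CC)(CC)CC)CCO[Si](CC)(CC)CC | intermediate
9 | dimethyl{2-[(1S)-2-(methoxycarbonyl)-1-(triethylsilyloxy)-3-(triisopropylsilyloxy)cyclopent-2-en-1-yl]ethoxy}sulfonium chloride | COC(=O)C1=C(O[Si](C(C)C)(C(C)C)C(C)C)CC[C@]1(O[Si](CC)(CC)CC)CCO[S+](C)C.[Cl-] | intermediate (not isolated)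
10 | methyl (5S)-5-(2-oxoethyl)-5-(triethylsilyloxy)-2-(triisopropylsilyloxy)cyclopent-1-ene-1-carboxylate | COC(=O)C1=C(O[Si](C(C)C)(C(C)C)C(C)C)CC[C@]1(O[Si](CC)(CC)CC)CC=O | intermediate
11 | hexyltriphenylphosphonium bromide | CCCCCC[P+](c1ccccc1)(c1ccccc1)c1ccccc1.[Br-] | starting material
12 | hexylidenetriphenylphosphorane | CCCCCC=P(c1ccccc1)(c1ccccc1)c1ccccc1 | intermediate (not isolated)
13 | methyl (5S)-5-[(2Z)-oct-2-en-1-yl]-5-(triethylsilyloxy)-2-(triisopropylsilyloxy)cyclopent-1-ene-1-carboxylate | CCCCC/C=C\C[C@@]1(O[Si](CC)(CC)CC)CCC(O[Si](C(C)C)(C(C)C)C(C)C)=C1C(=O)OC | intermediate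
14 | {(5S)-5-[(2Z)-oct-2-en-1-yl]-5-(triethylsilyloxy)-2-(triisopropylsilyloxy)cyclopent-1-en-1-yl}methanol | CCCCC/C=C\C[C@@]1(O[Si](CC)(CC)CC)CCC(O[Si](C(C)C)(C(C)C)C(C)C)=C1CO | intermediate
15 | (5S)-5-[(2Z)-oct-2-en-1-yl]-5-(triethylsilyloxy)-2-(triisopropylsilyloxy)cyclopent-1-ene-1-carbaldehyde | CCCCC/C=C\C[C@@]1(O[Si](CC)(CC)CC)CCC(O[Si](C(C)C)(C(C)C)C(C)C)=C1C=O | intermediate
16 | methyl hex-5-ynoate | C#CCCCC(=O)OC | starting material
17 | methyl (5E)-6-[chlorobis(cyclopentadienyl)zirconio]hex-5-enoate, Cp2Zr(Cl)CH=CH(CH2)3CO2CH3 (cyclopentadienyl rings written σ-bonded in the line notation) | COC(=O)CCC/C=C/[Zr](Cl)(C1C=CC=C1)C1C=CC=C1 | intermediate (not isolated)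
18 | methyl (5E)-6-(methylzincio)hex-5-enoate, CH3ZnCH=CH(CH2)3CO2CH3 | COC(=O)CCC/C=C/[Zn]C | intermediate (not isolated)
19 | methyl (5E)-7-hydroxy-7-{(5S)-5-[(2Z)-oct-2-en-1-yl]-5-(triethylsilyloxy)-2-(triisopropylsilyloxy)cyclopent-1-en-1-yl}hept-5-enoate (both C7 epimers) | CCCCC/C=C\C[C@@]1(O[Si](CC)(CC)CC)CCC(O[Si](C(C)C)(C(C)C)C(C)C)=C1C(O)/C=C/CCCC(=O)OC | intermediate
20 | methyl (5E,7E,12S,14Z)-9-oxo-12-(triethylsilyloxy)prosta-5,7,14-trien-1-oate | CCCCC/C=C\C[C@@]1(O[Si](CC)(CC)CC)CCC(=O)/C1=C/C=C/CCCC(=O)OC | intermediate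
21 | lithium C9-enolate of 20 (C9–OLi, C9=C10; alkene geometries and C12 arrangement as in 20) | CCCCC/C=C\C[C@@]1(O[Si](CC)(CC)CC)CC=C(O[Li])/C1=C/C=C/CCCC(=O)OC | intermediate (not isolated)
22 | C9 trimethylsilyl dienol ether of 20 (C9–OSiMe3, C9=C10; alkene geometries and C12 arrangement as in 20) | CCCCC/C=C\C[C@@]1(O[Si](CC)(CC)CC)CC=C(O[Si](C)(C)C)/C1=C/C=C/CCCC(=O)OC | intermediate (not isolated)
23 | methyl (5E,7E,12R,14Z)-10-bromo-9-oxo-12-(triethylsilyloxy)prosta-5,7,14-trien-1-oate (both C10 epimers) | CCCCC/C=C\C[C@@]1(O[Si](CC)(CC)CC)CC(Br)C(=O)/C1=C/C=C/CCCC(=O)OC | intermediate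
24 | lithium C9-enolate of 23 (C9–OLi, C9=C10–Br; otherwise as 23) | CCCCC/C=C\C[C@@]1(O[Si](CC)(CC)CC)CC(Br)=C(O[Li])/C1=C/C=C/CCCC(=O)OC | intermediate (not isolated)
25 | methyl (5E,7E,12R,14Z)-10-bromo-9-oxo-10-(phenylselanyl)-12-(triethylsilyloxy)prosta-5,7,14-trien-1-oate (both C10 epimers) | CCCCC/C=C\C[C@@]1(O[Si](CC)(CC)CC)CC(Br)([Se]c2ccccc2)C(=O)/C1=C/C=C/CCCC(=O)OC | intermediate (not isolated)
26 | methyl (5E,7E,12R,14Z)-10-bromo-9-oxo-10-(phenylseleninyl)-12-(triethylsilyloxy)prosta-5,7,14-trien-1-oate (selenoxide of 25) | CCCCC/C=C\C[C@@]1(O[Si](CC)(CC)CC)CC(Br)([Se](=O)c2ccccc2)C(=O)/C1=C/C=C/CCCC(=O)OC | intermediate (not isolated)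
27 | methyl (5E,7E,12R,14Z)-10-bromo-9-oxo-12-(triethylsilyloxy)prosta-5,7,10,14-tetraen-1-oate | CCCCC/C=C\C[C@@]1(O[Si](CC)(CC)CC)C=C(Br)C(=O)/C1=C/C=C/CCCC(=O)OC | intermediate
28 | methyl (5E,7E,12R,14Z)-10-bromo-12-hydroxy-9-oxoprosta-5,7,10,14-tetraen-1-oate | CCCCC/C=C\C[C@@]1(O)C=C(Br)C(=O)/C1=C/C=C/CCCC(=O)OC | target

**Step count and risk**

Total step count: 14. Longest linear sequence: 12 steps (from 1 through steps 1, 2 and 5–14, or equally from 4 through steps 3–14).

Steps most likely to fail:

1. Step 5 (proposed new method). What may go wrong: attack at the carbene carbon (cyclopropanation of the enol ether) instead of at C10, silyl transfer that leaves an open-chain adduct, or poor facial discrimination in the C8–C12 closure. The fallback uses known chemistry, takes C12 from an enantiopure epoxide instead of from the catalyst, sets out from 1 and comes back at 8. The dianion of 1 (NaH, then n-BuLi, THF, 0 °C) opens (R)-triethyl[2-(oxiran-2-yl)ethoxy]silane F1 (from commercial (R)-2-(oxiran-2-yl)ethanol, Et3SiCl, imidazole) at its CH2 terminus (BF3·OEt2, −78 °C) to give methyl (6S)-6-hydroxy-3-oxo-8-(triethylsilyloxy)octanoate F2. Silylation (Et3SiCl, imidazole) gives methyl (6S)-3-oxo-6,8-bis(triethylsilyloxy)octanoate F3, and diazo transfer (4-acetamidobenzenesulfonyl azide, Et3N) gives methyl (6S)-2-diazo-3-oxo-6,8-bis(triethylsilyloxy)octanoate F4. Rh2(OAc)4 in CH2Cl2 then effects carbenoid 1,5-insertion into the oxygen-activated C12–H bond with retention of configuration to give methyl (5S)-2-oxo-5-(triethylsilyloxy)-5-[2-(triethylsilyloxy)ethyl]cyclopentane-1-carboxylate F5, which i-Pr3SiOTf/Et3N converts into 8.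

2. Step 13. What may go wrong: C-selenenylation of the hindered bromo enolate may be slow and allow bromine exchange between enolate and ketone, or the selenium by-products may attack the polyene during the elimination. The fallback sets out from 23 and comes back at 27 by a second enol-ether bromination and E2 dehydrobromination. Ketone 23 is converted (LiN(SiMe3)2, Me3SiCl, THF, −78 °C) into its C9 trimethylsilyl bromo-enol ether F6, NBS at −78 °C gives the 10,10-dibromo ketone methyl (5E,7E,12R,14Z)-10,10-dibromo-9-oxo-12-(triethylsilyloxy)prosta-5,7,14-trien-1-oate F7, and Li2CO3/LiBr in DMF removes HBr across C10–C11 to give 27.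

3. Step 10. What may go wrong: the aldehyde is a vinylogous silyl formate next to a quaternary carbon and may be too weak an electrophile for the alkenylzinc, so that methyl transfer from zinc or O-to-O silyl migration in the alkoxide competes. The fallback sets out from 16 and comes back at 19 by a Nozaki–Hiyama–Kishi coupling. Hydrozirconation of 16 and iodinolysis (Cp2Zr(H)Cl, CH2Cl2; I2) give methyl (5E)-6-iodohex-5-enoate F8, whose alkenylchromium reagent (CrCl2, divalent chromium, with catalytic NiCl2, DMSO–THF, rt) adds to 15 to give 19.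

Further compounds
F1 | step 5 | (R)-triethyl[2-(oxiran-2-yl)ethoxy]silane | CC[Si](CC)(CC)OCC[C@@H]1CO1
F2 | step 5 | methyl (6S)-6-hydroxy-3-oxo-8-(triethylsilyloxy)octanoate | COC(=O)CC(=O)CC[C@H](O)CCO[Si](CC)(CC)CC
F3 | step 5 | methyl (6S)-3-oxo-6,8-bis(triethylsilyloxy)octanoate | COC(=O)CC(=O)CC[C@H](O[Si](CC)(CC)CC)CCO[Si](CC)(CC)CC
F4 | step 5 | methyl (6S)-2-diazo-3-oxo-6,8-bis(triethylsilyloxy)octanoate | COC(=O)C(=[N+]=[N-])C(=O)CC[C@H](O[Si](CC)(CC)CC)CCO[Si](CC)(CC)CC
F5 | step 5 | methyl (5S)-2-oxo-5-(triethylsilyloxy)-5-[2-(triethylsilyloxy)ethyl]cyclopentane-1-carboxylate | COC(=O)C1C(=O)CC[C@]1(O[Si](CC)(CC)CC)CCO[Si](CC)(CC)CC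
F6 | step 13 | C9 trimethylsilyl enol ether of 23 (C9–OSiMe3, C9=C10–Br; otherwise as 23) | CCCCC/C=C\C[C@@]1(O[Si](CC)(CC)CC)CC(Br)=C(O[Si](C)(C)C)/C1=C/C=C/CCCC(=O)OC
F7 | step 13 | methyl (5E,7E,12R,14Z)-10,10-dibromo-9-oxo-12-(triethylsilyloxy)prosta-5,7,14-trien-1-oate | CCCCC/C=C\C[C@@]1(O[Si](CC)(CC)CC)CC(Br)(Br)C(=O)/C1=C/C=C/CCCC(=O)OC
F8 | step 10 | methyl (5E)-6-iodohex-5-enoate | COC(=O)CCC/C=C/I
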